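## Structural features

The target (C42H30O24) is a linear, achiral heptamer of benzene rings A–G joined only by six diaryl ether oxygens and carrying eighteen free phenolic hydroxyls; there is no stereocentre, so no stereochemical relationship has to be set. From the 2,4,6-trihydroxyphenyl end the links are A1–O–B1, B4–O–C1, C6–O–D1, D4–O–E1, E6–O–F1 and F4–O–G1. Rings B, D and F are 3,5-dihydroxy-1,4-dioxygenated, rings C and E are pentaoxygenated (ether oxygens on the neighbouring carbons 1 and 6, hydroxyls on 3–5), and ring G is a 3,4,5-trihydroxyphenyl group. The chain is directional and has no symmetry element, although the pairs B–C, D–E and F–G repeat one motif. The free pyrogallol- and phloroglucinol-type rings are easily oxidised by air to quinones and are strong carbon nucleophiles, so every hydroxyl must stay masked until the last step, and the ethers on rings B, D and F should not see hot aqueous acid. The real difficulty lies in the ether bonds: each ends on at least one carbon flanked by two oxygenated carbons (A1, B4, D4, F4, C6, E6) and every ring is electron-rich, the worst case for Ullmann coupling and for nucleophilic aromatic substitution alike. Ring G offers a way round one of these bonds: G1 lies between two CH carbons (G2, G6) and G3–G5 are contiguously oxygenated, which is the pattern of a 3,4,5-trimethoxypyrylium ion whose ring oxygen is exchanged for a C–OAr carbon, so F4–O–G1 can be made as an O–CH2 alkyl ether and ring G grown onto it. In rings A, B and D an oxygen stands para, and in rings C and E ortho, to the ether carbon still to be bonded, so a formyl group there can act first as activator and then as latent hydroxyl.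

## Logic of the disconnections

34 from 33. The seventeen O–CH3 bonds are cut (the A4 hydroxyl is already free). The polyphenol cannot be carried through a synthesis, and one kind of protecting group that tolerates base, copper, peracid and hydrogenation keeps the plan simple. 33 is a stable, chromatographable compound. The forward step must cleave all seventeen ethers without breaking a diaryl C–O bond and must be worked up without oxygen.

33 from 30 and 21 (through 31 and 32). The A4 hydroxyl is traced back to a formyl group, then the A1–O bond is cut. The formyl group para to A1 makes the carbon between two methoxy groups electrophilic and is afterwards turned into the hydroxyl the target needs. Ring A then comes complete from 21. The demand is a C–O coupling at a doubly ortho-substituted carbon and clean aryl migration in the oxidation.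

30 from 27 and 21 (through 28 and 29). The same two cuts on ring B: B1 hydroxyl back to formyl, then B4–O. Ring B again comes from 21. The coupling is the most hindered type, because the phenol partner 27 also has an ortho aryloxy group.

27 from 24 and 17 (through 25 and 26). The C1 hydroxyl goes back to formyl and the C6–O bond is cut. Here the formyl group is ortho to the bromine-bearing carbon, and 17 delivers ring C with its three methoxy groups in place. The phenol partner 24 is unhindered, so the demand on the coupling is moderate.

24 from 20 and 21 (through 22 and 23). Ring D repeats the ring B logic: D1 hydroxyl from formyl, cut D4–O. The demand is the same as for 30.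

20 from 16 and 17 (through 18 and 19). Ring E repeats the ring C logic: E1 hydroxyl from formyl, cut E6–O. The nucleophile is the unhindered F1 phenol of 16.

16 from 15. The benzyl–O bond on F1 is cut. Benzyl is orthogonal to the methyl ethers and is removed under neutral conditions that leave diaryl ethers alone.

15 from 11 and 5 (through 12, 13 and 14). The bonds G1–G2 and G1–G6 are cut, which removes ring G as a ring and leaves its five oxygenated and CH carbons in 5 and its ether carbon G1 as the P-bearing CH2 of 11. The F4–O bond between two methoxylated carbons never has to be made by aryl coupling, and all three ring G oxygens arrive with 5. The forward step must direct the ylide to the alpha-carbon of 5 and must supply a second equivalent of base for the closing olefination.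

11 from 8 and 9 (through 10); 8 from 7; 7 from 6. The P–C bond and the O–CH2 bond are cut, then the benzyl–O4 bond, then the two O–H bonds of the hydroquinone. This reduces ring F to the purchased quinone 6. The demands are selective benzylation of the unhindered O4 and an O-chloromethylation that stops at the monoether.

5 from 4; 4 from 1 and 2 (through 3). The O–CH3 bond on C4 is cut, then the two C–C bonds made by formylation and the ring O–C bond. The pyrylium ion is reduced to a symmetrical ketone and a formate ester. The demand is formylation on both alpha-carbons of 1.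

## Other disconnections considered

Alternative 1: The cut runs through ring D (bonds D6–D1 and D4–D3) and divides the molecule into an EFG half, carried as the 4-aryloxyacetoacetate A1, and an ABC half, carried as the 3-aryloxypropiolate A2. In the forward step the enolate of A1 would add through C2 to the aryloxy-bearing alkyne carbon of A2, and the C4 enolate would then close onto the propiolate ester (Michael–Claisen), giving ring D in A3 as a dihydroxybenzoate with both ether oxygens in place.
- In its favour: it is a 3 + 3 union at the centre, so on convergence and longest linear sequence it is better than the chosen linear plan. It also forms D4–O–E1 and D1–O–C6 without any aryl C–O coupling, which is better than step 10 of the chosen plan. The phenol needed to make A1 is 20 of the chosen route.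
- Against it here: A3 carries an ester at D6 that the target lacks, so hydrolysis and decarboxylation of a hindered benzoate are added. A2 is an ynol ether of the hindered C6 phenol of an ABC trimer, which itself needs two difficult ether bonds. The Michael adduct is a beta-aryloxy acrylate that could expel the ABC phenoxide by addition–elimination instead of cyclising.
- Comparison: the annulation solves one of six linkages and leaves five to other chemistry, so the total step count would not fall, whereas the chosen plan treats all six with two repeating operations. On protecting groups and final deprotection the two plans are equal.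

Alternative 2: The cut is the bond between carbons a and f of ring C, leading back to the cyclobutenone A4, whose aryl group is the AB dimer. On heating, A4 would open by a 4π electrocyclic reaction to a dienylketene, close by a 6π reaction and tautomerise to the phenol A5.
- In its favour: all five oxygens of ring C are placed without ambiguity from a squaric ester. B4–O–C1 is made as a vinyl ether before ring C exists, the same philosophy as the chosen key step. The one free hydroxyl appears exactly on the carbon that must be arylated next, which the pyrylium step cannot do for a pentaoxygenated ring, so on this structural point it is better. The regiochemistry is fixed by connectivity, with no competing site of attack, which is also better than the chosen key step; the conditions are neutral and metal-free.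
- Against it here: it reaches only a trimer. It needs a 2-aryloxyvinyl organometallic from the hindered B4 phenol, a 1,2-addition, O-methylation of a tertiary alkoxide and the thermolysis, about five operations per ring against two (coupling, oxidation) in the chosen plan. The C6 hydroxyl of A5 is a hindered phenol that must then be joined to ring D through an electrophile without activation.
- Comparison: equal to the chosen key step in strategy and better in regiochemical certainty, but worse in step economy, and it leaves the A1–O–B1 bond and four further rings unsolved.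

Alternative 3: The cut removes ring B (bonds B2–B3 and B1–B6) and leads to the cyclobutenone A6, carrying the CDEFG pentamer on oxygen, and the ethynyl ether A7 of ring A. Heating would open A6 to a vinylketene, which adds to A7 in a [2+2] sense; 4π opening and 6π closure would then give A8 with a free B3 hydroxyl and a B5 ethyl ether (Danheiser benzannulation).
- In its favour: both oxygens flanking ring B (B4–O–C1 and B1–O–A1) are brought in as non-aryl ethers, so the two most hindered couplings of the chosen plan (steps 14 and 16) are avoided; on this point it is better. It is convergent at the end and its regiochemistry follows from the polarity of the ynol ether. The pentamer phenol needed for A6 is 27 of the chosen route.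
- Against it here: A6 must be made on the precious pentamer through an aryloxyketene cycloaddition. A7 is a reactive aryl ynol ether that has to survive the heating. The four-step pericyclic cascade has several points at which it could branch. The extra ethyl group is harmless, since the final dealkylation removes it.
- Comparison: it replaces four steps of the chosen plan (14–17) by about as many, so step economy is equal, and it gives no help with the five linkages inside the pentamer.

Key step: step 6

Remarks on the chemistry:
- Descriptor of 14: in the isomer that can cyclise, the chain carbons are cis across both double bonds. By the sequence rules this is 2E,4Z counted from the phosphonium carbon (2Z,4E from the aldehyde carbon), not Z,Z, because the methoxy oxygen outranks the chain carbon on the methoxylated alkene carbon next to the CH.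
- Design of the precursors: 11 is made without electrophilic chlorine reagents, which would attack its very electron-rich ring. In step 6 the ylide is added to the pyrylium salt and a separate second base is used, because the adduct is far more acidic than 11.
- Supply: 17 and 21 are taken as purchased compounds.

Step 1
Reactants: 1 1,3-dimethoxyacetone; 2 ethyl formate
Product: 4 3,5-dimethoxy-4H-pyran-4-one, via bis(hydroxymethylene) ketone 3 (not isolated)
Conditions: NaH, EtOH (cat.), excess 2, Et2O, 0 °C → rt; then conc. HCl, 0 °C → rt
Reagents that add atoms: none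
Why: Double Claisen formylation of the two alpha-methylene groups gives the bis-enolate of 3; on acidification one enol oxygen adds to the other formyl group and water is lost (cyclodehydration), the established route to symmetrical 3,5-disubstituted 4-pyranones.

Step 2
Reactants: 4 3,5-dimethoxy-4H-pyran-4-one
Product: 5 3,4,5-trimethoxypyrylium tetrafluoroborate
Conditions: Me3OBF4, CH2Cl2, rt; precipitation with Et2O, storage under argon
Reagents that add atoms: trimethyloxonium tetrafluoroborate, C[O+](C)C.F[B-](F)(F)F
Why: The carbonyl oxygen of a 4-pyranone is its nucleophilic site, and O-methylation with a hard oxonium salt gives the aromatic 4-methoxypyrylium ion, a standard preparation of such salts.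

Step 3
Reactants: 6 2,6-dimethoxy-1,4-benzoquinone
Product: 7 2,6-dimethoxybenzene-1,4-diol
Conditions: Na2S2O4, EtOAc/H2O, rt, argon; used at once
Reagents that add atoms: none
Why: Dithionite reduction of a quinone to its hydroquinone; the product is air-sensitive and is therefore taken straight into step 4.

Step 4
Reactants: 7 2,6-dimethoxybenzene-1,4-diol
Product: 8 4-(benzyloxy)-2,6-dimethoxyphenol
Conditions: BnBr (1.0 equiv), K2CO3 (1.0 equiv), degassed acetone, rt → 40 °C, argon
Reagents that add atoms: benzyl bromide, BrCc1ccccc1
Why: Williamson etherification; the O4 hydroxyl is unhindered and, being meta to both methoxy groups, the more acidic one, so one equivalent of base and halide should alkylate it in preference to O1, which is flanked by two methoxy groups.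

Step 5
Reactants: 8 4-(benzyloxy)-2,6-dimethoxyphenol; 9 triphenylphosphine
Product: 11 {[4-(benzyloxy)-2,6-dimethoxyphenoxy]methyl}triphenylphosphonium chloride, via chloromethyl ether 10 (not isolated)
Conditions: NaH, BrCH2Cl (20 equiv), THF, 0 → 60 °C; evaporation, filtration in toluene under argon; 9, toluene, 90 °C
Reagents that add atoms: bromochloromethane, ClCBr
Why: O-Alkylation of the hindered sodium phenoxide with a large excess of bromochloromethane displaces bromide and should stop at the chloromethyl ether, as known for 2,6-disubstituted phenols. The alpha-chloro ether then quaternises triphenylphosphine (SN2), and the salt crystallises from toluene away from any neutral bis(aryloxy)methane.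

Step 6
Reactants: 11 {[4-(benzyloxy)-2,6-dimethoxyphenoxy]methyl}triphenylphosphonium chloride; 5 3,4,5-trimethoxypyrylium tetrafluoroborate
Product: 15 5-[4-(benzyloxy)-2,6-dimethoxyphenoxy]-1,2,3-trimethoxybenzene, via ylide 12 (not isolated), via 2H-pyran adduct 13 (not isolated), via dienal phosphonium salt 14 (not isolated)
Conditions: NaN(SiMe3)2 (1.0 equiv), THF, −78 °C; cannulation into 5 (1.1 equiv), MeCN/CH2Cl2, −60 → 0 °C; KOC(CH3)3 (1.1 equiv), 0 °C → rt
Reagents that add atoms: none
Why: This is the known ring transformation of pyrylium salts into benzenes by alkylidenephosphoranes, applied with an aryloxymethylene ylide and an alpha-unsubstituted pyrylium ion. Ylide 12 adds through carbon to C2 of 5 (C2 and C6 are equivalent) to give 2H-pyran 13, which opens in a thermal 6π electrocyclic reaction to dienal 14; 13 and 14 interconvert, so the geometry of the new alkene is not critical and the isomer that can cyclise is drained. KOC(CH3)3 then removes the proton alpha to phosphorus, which is acidic because the resulting ylide is conjugated through the diene with the aldehyde. Ring G closes by 6-exo-trig attack of the ylide carbon on the formyl carbon (intramolecular Wittig reaction); collapse of the oxaphosphetane expels triphenylphosphine oxide and forms G1–G6, G1–G2 having been formed in the addition, and aromatisation makes the closure irreversible. No stereocentre is created in 15, and the stereocentres of 13 and 14 are destroyed. The step needs alpha- rather than gamma-attack and C–C bond formation rather than transfer of the O-methyl group of 5 to the ylide: the alpha-carbons are unsubstituted and adjacent to the positively charged oxygen, whereas C4 is shielded by two methoxy neighbours and deactivated by donation from its own methoxy group. Adding cold 12 to a slight excess of 5 keeps free ylide from deprotonating the more acidic adduct or being methylated, and the whole sequence runs below room temperature, where the alkoxy ylide is stable.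

Step 7
Reactants: 15 5-[4-(benzyloxy)-2,6-dimethoxyphenoxy]-1,2,3-trimethoxybenzene
Product: 16 3,5-dimethoxy-4-(3,4,5-trimethoxyphenoxy)phenol
Conditions: H2 (1 atm), Pd/C, EtOAc/MeOH, rt
Reagents that add atoms: none
Why: Hydrogenolysis of the benzyl aryl ether; methyl and diaryl ethers are inert under these conditions.

Step 8
Reactants: 16 3,5-dimethoxy-4-(3,4,5-trimethoxyphenoxy)phenol; 17 2-bromo-3,4,5-trimethoxybenzaldehyde
Product: 18 2-[3,5-dimethoxy-4-(3,4,5-trimethoxyphenoxy)phenoxy]-3,4,5-trimethoxybenzaldehyde (EFG aldehyde)
Conditions: CuI (10 mol%), picolinic acid (20 mol%), K3PO4, DMSO, 90 °C, argon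
Reagents that add atoms: none
Why: Ullmann-type diaryl ether synthesis between an unhindered phenol and an aryl bromide whose ortho-formyl group makes the carbon electron-poor and can chelate copper. The aldehyde has no enolisable hydrogen and should survive the phosphate base.

Step 9
Reactants: 18 EFG aldehyde
Product: 20 2-[3,5-dimethoxy-4-(3,4,5-trimethoxyphenoxy)phenoxy]-3,4,5-trimethoxyphenol (EFG phenol), via EFG aryl formate 19 (not isolated)
Conditions: mCPBA (1.3 equiv), CH2Cl2, 0 °C → rt; then K2CO3 (cat.), MeOH, rt
Reagents that add atoms: 3-chloroperoxybenzoic acid (mCPBA), OOC(=O)c1cccc(Cl)c1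
Why: Baeyer–Villiger oxidation of an electron-rich benzaldehyde; the ortho-aryloxy and para-methoxy groups favour aryl over hydride migration, and the aryl formate is cleaved by methanolysis after the excess peracid has been washed out.

Step 10
Reactants: 20 EFG phenol; 21 4-bromo-3,5-dimethoxybenzaldehyde
Product: 22 4-{2-[3,5-dimethoxy-4-(3,4,5-trimethoxyphenoxy)phenoxy]-3,4,5-trimethoxyphenoxy}-3,5-dimethoxybenzaldehyde (DEFG aldehyde)
Conditions: CuI (20 mol%), picolinic acid (40 mol%), K3PO4, DMSO, 110 °C, argon
Reagents that add atoms: none
Why: Ullmann-type etherification with a copper–picolinate catalyst, a system suited to ortho-substituted partners; the para-formyl group makes the bromide electron-poor, which offsets the two flanking methoxy groups.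

Step 11
Reactants: 22 DEFG aldehyde
Product: 24 4-{2-[3,5-dimethoxy-4-(3,4,5-trimethoxyphenoxy)phenoxy]-3,4,5-trimethoxyphenoxy}-3,5-dimethoxyphenol (DEFG phenol), via DEFG aryl formate 23 (not isolated)
Conditions: mCPBA (1.3 equiv), CH2Cl2, 0 °C → rt; then K2CO3 (cat.), MeOH, rt
Reagents that add atoms: 3-chloroperoxybenzoic acid (mCPBA), OOC(=O)c1cccc(Cl)c1
Why: Baeyer–Villiger oxidation; the para-aryloxy group directs aryl migration as in 3,4,5-trialkoxybenzaldehydes, and methanolysis frees the D1 phenol.

Step 12
Reactants: 24 DEFG phenol; 17 2-bromo-3,4,5-trimethoxybenzaldehyde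
Product: 25 CDEFG aldehyde (2-aryloxy-3,4,5-trimethoxybenzaldehyde whose aryl group is that of 24, joined through the D1 oxygen to C6; formyl on C1)
Conditions: CuI (10 mol%), picolinic acid (20 mol%), K3PO4, DMSO, 90 °C, argon
Reagents that add atoms: none
Why: Same Ullmann-type coupling as step 8: unhindered phenol, ortho-formyl-activated bromide.

Step 13
Reactants: 25 CDEFG aldehyde
Product: 27 CDEFG phenol (free C1 hydroxyl), via CDEFG aryl formate 26 (not isolated)
Conditions: mCPBA (1.3 equiv), CH2Cl2, 0 °C → rt; then K2CO3 (cat.), MeOH, rt
Reagents that add atoms: 3-chloroperoxybenzoic acid (mCPBA), OOC(=O)c1cccc(Cl)c1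
Why: Baeyer–Villiger oxidation and formate methanolysis as in step 9; the ortho-aryloxy and para-methoxy groups secure aryl migration.

Step 14
Reactants: 27 CDEFG phenol; 21 4-bromo-3,5-dimethoxybenzaldehyde
Product: 28 BCDEFG aldehyde (4-aryloxy-3,5-dimethoxybenzaldehyde whose aryl group is that of 27, joined through the C1 oxygen to B4; formyl on B1)
Conditions: CuI (20 mol%), picolinic acid (40 mol%), K3PO4, DMSO, 110 °C, argon
Reagents that add atoms: none
Why: Same Ullmann-type coupling as step 10, with the para-formyl group activating the bromide between two methoxy groups.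

Step 15
Reactants: 28 BCDEFG aldehyde
Product: 30 BCDEFG phenol (free B1 hydroxyl), via BCDEFG aryl formate 29 (not isolated)
Conditions: mCPBA (1.3 equiv), CH2Cl2, 0 °C → rt; then K2CO3 (cat.), MeOH, rt
Reagents that add atoms: 3-chloroperoxybenzoic acid (mCPBA), OOC(=O)c1cccc(Cl)c1
Why: Baeyer–Villiger oxidation and formate methanolysis as in step 11.

Step 16
Reactants: 30 BCDEFG phenol; 21 4-bromo-3,5-dimethoxybenzaldehyde
Product: 31 heptamer aldehyde (4-aryloxy-3,5-dimethoxybenzaldehyde whose aryl group is that of 30, joined through the B1 oxygen to A1; formyl on A4)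
Conditions: CuI (20 mol%), picolinic acid (40 mol%), K3PO4, DMSO, 110 °C, argon
Reagents that add atoms: none
Why: Ullmann-type coupling as in step 10; here the phenol is unhindered, so this is the easiest of the three couplings with 21.

Step 17
Reactants: 31 heptamer aldehyde
Product: 33 heptamer phenol (heptadecamethyl ether of the target with free A4 hydroxyl), via heptamer aryl formate 32 (not isolated)
Conditions: mCPBA (1.3 equiv), CH2Cl2, 0 °C → rt; then K2CO3 (cat.), MeOH, rt
Reagents that add atoms: 3-chloroperoxybenzoic acid (mCPBA), OOC(=O)c1cccc(Cl)c1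
Why: Baeyer–Villiger oxidation and formate methanolysis as in step 11; this sets the last oxygen of ring A.

Step 18
Reactants: 33 heptamer phenol
Product: 34 CNP0292517.0 (target)
Conditions: BBr3 (30 equiv), CH2Cl2, −78 °C → rt, argon; MeOH, then degassed H2O, 0 °C; reversed-phase isolation under argon
Reagents that add atoms: none
Why: Lewis-acid cleavage of aryl methyl ethers by bromide attack on the O-methyl carbon of the borane adducts; diaryl ethers have no such alkyl carbon and should persist, and the cold, oxygen-free work-up protects the polyphenol.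

## Compound list

1 | 1,3-dimethoxyacetone (1,3-dimethoxypropan-2-one) | COCC(=O)COC | starting material
2 | ethyl formate | CCOC=O | starting material
3 | 1,5-dihydroxy-2,4-dimethoxypenta-1,4-dien-3-one (bis-enol of 2,4-dimethoxy-3-oxopentanedial, present as disodium salt; alkene geometry undefined) | COC(=CO)C(=O)C(OC)=CO | intermediate (not isolated)
4 | 3,5-dimethoxy-4H-pyran-4-one | COC1=COC=C(OC)C1=O | intermediate
5 | 3,4,5-trimethoxypyrylium tetrafluoroborate | COc1c[o+]cc(OC)c1OC.F[B-](F)(F)F | intermediate
6 | 2,6-dimethoxy-1,4-benzoquinone | COC1=CC(=O)C=C(OC)C1=O | starting material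
7 | 2,6-dimethoxybenzene-1,4-diol | COc1cc(O)cc(OC)c1O | intermediate
8 | 4-(benzyloxy)-2,6-dimethoxyphenol | COc1cc(OCc2ccccc2)cc(OC)c1O | intermediate
9 | triphenylphosphine | c1ccc(cc1)P(c1ccccc1)c1ccccc1 | starting material
10 | 5-(benzyloxy)-2-(chloromethoxy)-1,3-dimethoxybenzene | COc1cc(OCc2ccccc2)cc(OC)c1OCCl | intermediate (not isolated)
11 | {[4-(benzyloxy)-2,6-dimethoxyphenoxy]methyl}triphenylphosphonium chloride | COc1cc(OCc2ccccc2)cc(OC)c1OC[P+](c1ccccc1)(c1ccccc1)c1ccccc1.[Cl-] | intermediate
12 | {[4-(benzyloxy)-2,6-dimethoxyphenoxy]methylidene}triphenyl-λ5-phosphane (ylide) | COc1cc(OCc2ccccc2)cc(OC)c1OC=P(c1ccccc1)(c1ccccc1)c1ccccc1 | intermediate (not isolated)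
13 | {[4-(benzyloxy)-2,6-dimethoxyphenoxy](3,4,5-trimethoxy-2H-pyran-2-yl)methyl}triphenylphosphonium tetrafluoroborate (racemic mixture of diastereomers) | COC1=C(OC)C(OC)=COC1C(Oc1c(OC)cc(OCc2ccccc2)cc1OC)[P+](c1ccccc1)(c1ccccc1)c1ccccc1.F[B-](F)(F)F | intermediate (not isolated)
14 | {(2E,4Z)-1-[4-(benzyloxy)-2,6-dimethoxyphenoxy]-3,4,5-trimethoxy-6-oxohexa-2,4-dien-1-yl}triphenylphosphonium tetrafluoroborate (racemic) | O=C/C(OC)=C(OC)\C(OC)=C/C(Oc1c(OC)cc(OCc2ccccc2)cc1OC)[P+](c1ccccc1)(c1ccccc1)c1ccccc1.F[B-](F)(F)F | intermediate (not isolated)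
15 | 5-[4-(benzyloxy)-2,6-dimethoxyphenoxy]-1,2,3-trimethoxybenzene (protected FG dimer) | COc1cc(OCc2ccccc2)cc(OC)c1Oc1cc(OC)c(OC)c(OC)c1 | intermediate
16 | 3,5-dimethoxy-4-(3,4,5-trimethoxyphenoxy)phenol (FG phenol) | COc1cc(O)cc(OC)c1Oc1cc(OC)c(OC)c(OC)c1 | intermediate
17 | 2-bromo-3,4,5-trimethoxybenzaldehyde | COc1cc(C=O)c(Br)c(OC)c1OC | starting material
18 | 2-[3,5-dimethoxy-4-(3,4,5-trimethoxyphenoxy)phenoxy]-3,4,5-trimethoxybenzaldehyde (EFG aldehyde) | COc1cc(C=O)c(Oc2cc(OC)c(Oc3cc(OC)c(OC)c(OC)c3)c(OC)c2)c(OC)c1OC | intermediate
19 | 2-[3,5-dimethoxy-4-(3,4,5-trimethoxyphenoxy)phenoxy]-3,4,5-trimethoxyphenyl formate | COc1cc(OC=O)c(Oc2cc(OC)c(Oc3cc(OC)c(OC)c(OC)c3)c(OC)c2)c(OC)c1OC | intermediate (not isolated)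
20 | 2-[3,5-dimethoxy-4-(3,4,5-trimethoxyphenoxy)phenoxy]-3,4,5-trimethoxyphenol (EFG phenol) | COc1cc(O)c(Oc2cc(OC)c(Oc3cc(OC)c(OC)c(OC)c3)c(OC)c2)c(OC)c1OC | intermediate
21 | 4-bromo-3,5-dimethoxybenzaldehyde | COc1cc(C=O)cc(OC)c1Br | starting material
22 | 4-{2-[3,5-dimethoxy-4-(3,4,5-trimethoxyphenoxy)phenoxy]-3,4,5-trimethoxyphenoxy}-3,5-dimethoxybenzaldehyde (DEFG aldehyde) | COc1cc(C=O)cc(OC)c1Oc1cc(OC)c(OC)c(OC)c1Oc1cc(OC)c(Oc2cc(OC)c(OC)c(OC)c2)c(OC)c1 | intermediate
23 | 4-{2-[3,5-dimethoxy-4-(3,4,5-trimethoxyphenoxy)phenoxy]-3,4,5-trimethoxyphenoxy}-3,5-dimethoxyphenyl formate | COc1cc(OC=O)cc(OC)c1Oc1cc(OC)c(OC)c(OC)c1Oc1cc(OC)c(Oc2cc(OC)c(OC)c(OC)c2)c(OC)c1 | intermediate (not isolated)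
24 | 4-{2-[3,5-dimethoxy-4-(3,4,5-trimethoxyphenoxy)phenoxy]-3,4,5-trimethoxyphenoxy}-3,5-dimethoxyphenol (DEFG phenol) | COc1cc(O)cc(OC)c1Oc1cc(OC)c(OC)c(OC)c1Oc1cc(OC)c(Oc2cc(OC)c(OC)c(OC)c2)c(OC)c1 | intermediate
25 | 2-(4-{2-[3,5-dimethoxy-4-(3,4,5-trimethoxyphenoxy)phenoxy]-3,4,5-trimethoxyphenoxy}-3,5-dimethoxyphenoxy)-3,4,5-trimethoxybenzaldehyde (CDEFG aldehyde) | COc1cc(C=O)c(Oc2cc(OC)c(Oc3cc(OC)c(OC)c(OC)c3Oc3cc(OC)c(Oc4cc(OC)c(OC)c(OC)c4)c(OC)c3)c(OC)c2)c(OC)c1OC | intermediate
26 | formate ester of 27 (CDEFG aryl formate, formyloxy on C1) | COc1cc(OC=O)c(Oc2cc(OC)c(Oc3cc(OC)c(OC)c(OC)c3Oc3cc(OC)c(Oc4cc(OC)c(OC)c(OC)c4)c(OC)c3)c(OC)c2)c(OC)c1OC | intermediate (not isolated)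
27 | 2-(4-{2-[3,5-dimethoxy-4-(3,4,5-trimethoxyphenoxy)phenoxy]-3,4,5-trimethoxyphenoxy}-3,5-dimethoxyphenoxy)-3,4,5-trimethoxyphenol (CDEFG phenol) | COc1cc(O)c(Oc2cc(OC)c(Oc3cc(OC)c(OC)c(OC)c3Oc3cc(OC)c(Oc4cc(OC)c(OC)c(OC)c4)c(OC)c3)c(OC)c2)c(OC)c1OC | intermediate
28 | 4-[2-(4-{2-[3,5-dimethoxy-4-(3,4,5-trimethoxyphenoxy)phenoxy]-3,4,5-trimethoxyphenoxy}-3,5-dimethoxyphenoxy)-3,4,5-trimethoxyphenoxy]-3,5-dimethoxybenzaldehyde (BCDEFG aldehyde) | COc1cc(C=O)cc(OC)c1Oc1cc(OC)c(OC)c(OC)c1Oc1cc(OC)c(Oc2cc(OC)c(OC)c(OC)c2Oc2cc(OC)c(Oc3cc(OC)c(OC)c(OC)c3)c(OC)c2)c(OC)c1 | intermediate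
29 | formate ester of 30 (BCDEFG aryl formate, formyloxy on B1) | COc1cc(OC=O)cc(OC)c1Oc1cc(OC)c(OC)c(OC)c1Oc1cc(OC)c(Oc2cc(OC)c(OC)c(OC)c2Oc2cc(OC)c(Oc3cc(OC)c(OC)c(OC)c3)c(OC)c2)c(OC)c1 | intermediate (not isolated)
30 | 4-[2-(4-{2-[3,5-dimethoxy-4-(3,4,5-trimethoxyphenoxy)phenoxy]-3,4,5-trimethoxyphenoxy}-3,5-dimethoxyphenoxy)-3,4,5-trimethoxyphenoxy]-3,5-dimethoxyphenol (BCDEFG phenol) | COc1cc(O)cc(OC)c1Oc1cc(OC)c(OC)c(OC)c1Oc1cc(OC)c(Oc2cc(OC)c(OC)c(OC)c2Oc2cc(OC)c(Oc3cc(OC)c(OC)c(OC)c3)c(OC)c2)c(OC)c1 | intermediate
31 | 4-{4-[2-(4-{2-[3,5-dimethoxy-4-(3,4,5-trimethoxyphenoxy)phenoxy]-3,4,5-trimethoxyphenoxy}-3,5-dimethoxyphenoxy)-3,4,5-trimethoxyphenoxy]-3,5-dimethoxyphenoxy}-3,5-dimethoxybenzaldehyde (heptamer aldehyde) | COc1cc(C=O)cc(OC)c1Oc1cc(OC)c(Oc2cc(OC)c(OC)c(OC)c2Oc2cc(OC)c(Oc3cc(OC)c(OC)c(OC)c3Oc3cc(OC)c(Oc4cc(OC)c(OC)c(OC)c4)c(OC)c3)c(OC)c2)c(OC)c1 | intermediate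
32 | formate ester of 33 (heptamer aryl formate, formyloxy on A4) | COc1cc(OC=O)cc(OC)c1Oc1cc(OC)c(Oc2cc(OC)c(OC)c(OC)c2Oc2cc(OC)c(Oc3cc(OC)c(OC)c(OC)c3Oc3cc(OC)c(Oc4cc(OC)c(OC)c(OC)c4)c(OC)c3)c(OC)c2)c(OC)c1 | intermediate (not isolated)
33 | 4-{4-[2-(4-{2-[3,5-dimethoxy-4-(3,4,5-trimethoxyphenoxy)phenoxy]-3,4,5-trimethoxyphenoxy}-3,5-dimethoxyphenoxy)-3,4,5-trimethoxyphenoxy]-3,5-dimethoxyphenoxy}-3,5-dimethoxyphenol (heptadecamethyl ether of the target, free A4 hydroxyl) | COc1cc(O)cc(OC)c1Oc1cc(OC)c(Oc2cc(OC)c(OC)c(OC)c2Oc2cc(OC)c(Oc3cc(OC)c(OC)c(OC)c3Oc3cc(OC)c(Oc4cc(OC)c(OC)c(OC)c4)c(OC)c3)c(OC)c2)c(OC)c1 | intermediate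
34 | CNP0292517.0, 2-{4-[2-(4-{2-[3,5-dihydroxy-4-(3,4,5-trihydroxyphenoxy)phenoxy]-3,4,5-trihydroxyphenoxy}-3,5-dihydroxyphenoxy)-3,4,5-trihydroxyphenoxy]-3,5-dihydroxyphenoxy}benzene-1,3,5-triol | Oc1cc(O)c(Oc2cc(O)c(Oc3cc(O)c(O)c(O)c3Oc3cc(O)c(Oc4cc(O)c(O)c(O)c4Oc4cc(O)c(Oc5cc(O)c(O)c(O)c5)c(O)c4)c(O)c3)c(O)c2)c(O)c1 | target

## Step count and least certain steps

Total step count: 18. Longest linear sequence: 16 steps (6 to 34, steps 3–18); the branch from 1 to 5 (steps 1 and 2) joins at step 6.

Step 6 (key step). The ylide may attack C4 with loss of methoxide, or the O-methyl group of 5 may be transferred to the ylide carbon. Proton transfer from the acidic adduct to unreacted ylide, hydrolytic opening of 5 by traces of water and thermal decay of the alkoxy ylide are further losses. The cause is that a 4-methoxypyrylium ion is both an ambident electrophile and a methylating agent. Fallback: setting out from 8, an Ullmann-type etherification with purchased 5-bromo-1,2,3-trimethoxybenzene (CuI, picolinic acid, K3PO4, DMSO, 100 °C) should give 15 directly, where the route is rejoined. A hindered phenol with an unhindered bromide is the favourable combination for this catalyst. The fallback makes no new compound (F0), but it gives up the ring construction and forms the flanked F4–O bond by coupling.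

Step 10 (and steps 14 and 16, which are of the same kind). Substitution at a bromine-bearing carbon between two methoxy groups may be too slow, especially in steps 10 and 14 where the phenol also has an ortho substituent. Protodebromination of 21 or base-induced loss of the aldehyde could then take over. Fallback: an uncatalysed nucleophilic aromatic substitution at a small fluoride leaving group. Setting out from 21, acetalisation with ethylene glycol (TsOH, toluene, reflux) would give 2-(4-bromo-3,5-dimethoxyphenyl)-1,3-dioxolane F1. Bromine–lithium exchange (n-BuLi, THF, −78 °C) and fluorination with N-fluorobenzenesulfonimide would give 2-(4-fluoro-3,5-dimethoxyphenyl)-1,3-dioxolane F2. Aqueous HCl would release 4-fluoro-3,5-dimethoxybenzaldehyde F3. Heating 20 with F3 and Cs2CO3 in DMSO at 120 °C should then give 22, where the route is rejoined; the same F3 would serve with 27 and 30 to rejoin at 28 and 31.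

Step 5. A second substitution may turn the chloromethyl ether into the bis(aryloxy)methane, or moisture may hydrolyse it before quaternisation. The cause is that the alpha-chloro ether is more reactive than the dihalomethane it is made from. Fallback: setting out from 8, alkylation with chloromethyl methyl sulfide (NaH, NaI, DMF) would give 5-(benzyloxy)-1,3-dimethoxy-2-[(methylsulfanyl)methoxy]benzene F4. Treatment with SO2Cl2 in CH2Cl2 at −78 °C, with cyclohexene present to trap the sulfenyl chloride, would convert F4 into 10, which is quaternised with 9 to rejoin the route at 11.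

Step 18. Dealkylation may stop short of all seventeen ethers as partly cleaved borates precipitate. The product may also be oxidised during isolation, or a diaryl ether on rings B, D or F may be cleaved if the acidic quench warms. Fallback: setting out from 33, the crude product of the BBr3 treatment would be acetylated without isolation (Ac2O, pyridine) to the octadecaacetate of the target F5, which is stable and can be purified on silica. Deacetylation under argon (NaOCH3 cat., degassed MeOH, then acidic resin) would then give 34.

Step 1. The second formylation may fail, leaving the mono-formyl ketone, which can self-condense under the basic conditions. Fallback: setting out from 1, heating with N,N-dimethylformamide dimethyl acetal would give 1,5-bis(dimethylamino)-2,4-dimethoxypenta-1,4-dien-3-one F6, and aqueous HCl would cyclise it to 4, where the route is rejoined.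

## Further compounds

F0 | step 6 | none | none
F1 | step 10 | 2-(4-bromo-3,5-dimethoxyphenyl)-1,3-dioxolane | COc1cc(C2OCCO2)cc(OC)c1Br
F2 | step 10 | 2-(4-fluoro-3,5-dimethoxyphenyl)-1,3-dioxolane | COc1cc(C2OCCO2)cc(OC)c1F
F3 | step 10 | 4-fluoro-3,5-dimethoxybenzaldehyde | COc1cc(C=O)cc(OC)c1F
F4 | step 5 | 5-(benzyloxy)-1,3-dimethoxy-2-[(methylsulfanyl)methoxy]benzene | COc1cc(OCc2ccccc2)cc(OC)c1OCSC
F5 | step 18 | octadecaacetate of the target | CC(=O)Oc1cc(OC(C)=O)c(Oc2cc(OC(C)=O)c(Oc3cc(OC(C)=O)c(OC(C)=O)c(OC(C)=O)c3Oc3cc(OC(C)=O)c(Oc4cc(OC(C)=O)c(OC(C)=O)c(OC(C)=O)c4Oc4cc(OC(C)=O)c(Oc5cc(OC(C)=O)c(OC(C)=O)c(OC(C)=O)c5)c(OC(C)=O)c4)c(OC(C)=O)c3)c(OC(C)=O)c2)c(OC(C)=O)c1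
F6 | step 1 | 1,5-bis(dimethylamino)-2,4-dimethoxypenta-1,4-dien-3-one (alkene geometry undefined) | CN(C)C=C(OC)C(=O)C(OC)=CN(C)C
A1 | alternative 1 | methyl 4-(aryloxy)-3-oxobutanoate, aryl = permethylated EFG trimer bonded through the E1 oxygen | COC(=O)CC(=O)COc1cc(OC)c(OC)c(OC)c1Oc1cc(OC)c(Oc2cc(OC)c(OC)c(OC)c2)c(OC)c1
A2 | alternative 1 | methyl 3-(aryloxy)prop-2-ynoate, aryl = permethylated ABC trimer bonded through the C6 oxygen | COC(=O)C#COc1c(OC)c(OC)c(OC)cc1Oc1c(OC)cc(Oc2c(OC)cc(OC)cc2OC)cc1OC
A3 | alternative 1 | heptamer with free D3 and D5 hydroxyls and methyl ester on D6 | COc1cc(OC)c(Oc2cc(OC)c(Oc3cc(OC)c(OC)c(OC)c3Oc3cc(O)c(Oc4cc(OC)c(OC)c(OC)c4Oc4cc(OC)c(Oc5cc(OC)c(OC)c(OC)c5)c(OC)c4)c(O)c3C(=O)OC)c(OC)c2)c(OC)c1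
A4 | alternative 2 | 2,3,4-trimethoxy-4-[(E)-2-(aryloxy)ethenyl]cyclobut-2-en-1-one (racemic), aryl = permethylated AB dimer bonded through the B4 oxygen | COC1=C(OC)C(OC)(/C=C/Oc2c(OC)cc(Oc3c(OC)cc(OC)cc3OC)cc2OC)C1=O
A5 | alternative 2 | permethylated ABC trimer with free hydroxyl on C6 | COc1cc(OC)c(Oc2cc(OC)c(Oc3cc(OC)c(OC)c(OC)c3O)c(OC)c2)c(OC)c1
A6 | alternative 3 | 4-(aryloxy)-3-ethoxycyclobut-2-en-1-one (racemic), aryl = permethylated CDEFG pentamer bonded through the C1 oxygen | CCOC1=CC(=O)C1Oc1cc(OC)c(OC)c(OC)c1Oc1cc(OC)c(Oc2cc(OC)c(OC)c(OC)c2Oc2cc(OC)c(Oc3cc(OC)c(OC)c(OC)c3)c(OC)c2)c(OC)c1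
A7 | alternative 3 | 2-(ethynyloxy)-1,3,5-trimethoxybenzene | C#COc1c(OC)cc(OC)cc1OC
A8 | alternative 3 | protected heptamer with free B3 hydroxyl and B5 ethyl ether | COc1cc(OC)c(Oc2cc(O)c(Oc3cc(OC)c(OC)c(OC)c3Oc3cc(OC)c(Oc4cc(OC)c(OC)c(OC)c4Oc4cc(OC)c(Oc5cc(OC)c(OC)c(OC)c5)c(OC)c4)c(OC)c3)c(OCC)c2)c(OC)c1
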